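**Plan**

- Ring numbering: O1–O2–C3–C4–C5–C6. C3 carries CH2CO2H, C4 a methyl group, C6 a methyl group and the chain C7–C16 (methyl groups on C8 and C12, phenyl on C16).
- Retrosynthetic cuts, in order: C4–C5 (drawn as a C4=C5 alkene and cut by ring-closing metathesis), C3–O2 (hydroperoxide addition to a dienal), C6–O1 (epoxide perhydrolysis), C5–C6 (sulfur ylide on a methyl ketone), C6–C7 (Grignard reagent on a Weinreb amide), C9–C10 (copper-catalysed alkyl–alkyl coupling), C15–C16 (cross-metathesis with styrene).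
- Enabling feature: the O1–O2 bridge ties C3 to C6, so the adjacent ring carbons C4 (CH–CH3) and C5 (CH2) can be the inner carbons of an alkenyl group on C3 and a vinyl group on C6, held six atoms apart.
- Forward order: side chain (steps 1–5), C6 epoxide and tertiary hydroperoxide (6, 7), acyclic C6–O–O–C3 peroxide (9), diene (10–12), ring closure at C4–C5 (13), saturation (14). The carboxylic acid is carried free from step 10.
- Stereochemistry: C12 from (S)-citronellyl bromide; C8 from (S)-3-bromo-2-methylpropan-1-ol; C6 from a catalyst-controlled epoxidation followed by invertive perhydrolysis; C3 from an amine-catalysed peroxidation; C4 from hydrogen delivery to the ring face anti to the C3 and C6 side chains.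

Key step: step 13

Assumption (step 6): the binaphthoxide antipode written is the one expected to add the ylide to the Re face of ketone 12; if the sense proves opposite, the mirror-image complex is used.

**Step 1**
Reactants: 1 (S)-citronellyl bromide; 2 styrene
Product: 3 [(1E,5S)-7-bromo-5-methylhept-1-en-1-yl]benzene
Conditions: second-generation Hoveyda–Grubbs catalyst RuCl2(H2IMes)(=CH-C6H4-2-O-i-Pr) (5 mol %), 2 (5 equiv), CH2Cl2, 40 °C
Reagents that add atoms: none
Why: Olefin cross-metathesis of the trisubstituted prenyl-type alkene with styrene, driven by loss of a volatile alkene; the C12 centre of the chiral-pool bromide is remote and untouched.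

**Step 2**
Reactants: 3 [(1E,5S)-7-bromo-5-methylhept-1-en-1-yl]benzene
Product: 4 (S)-1-bromo-3-methyl-7-phenylheptane
Conditions: H2 (1 atm), 5% Pt/C, EtOAc, rt
Reagents that add atoms: none
Why: Heterogeneous hydrogenation of the styrenyl C=C; Pt/C in EtOAc should leave the primary C–Br bond and the arene intact.

**Step 3**
Reactants: 4 (S)-1-bromo-3-methyl-7-phenylheptane; 5 (S)-3-bromo-2-methylpropan-1-ol
Product: 8 (2R,6S)-2,6-dimethyl-10-phenyldecan-1-ol, via Grignard reagent 6 (not isolated), via magnesium alkoxide 7 (not isolated)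
Conditions: 4, Mg, THF, 50 °C; 5, MeMgCl (1 equiv), THF, −20 °C; combine, Li2CuCl4 (3 mol %), −20 °C → rt; 1 M HCl
Reagents that add atoms: none
Why: Copper-catalysed alkyl–alkyl cross-coupling of a primary Grignard reagent with a primary bromide (the hydroxyl masked as its alkoxide); neither stereocentre takes part, and the change from S in 5 to R in 8 is only a change of CIP priority.

**Step 4**
Reactants: 8 (2R,6S)-2,6-dimethyl-10-phenyldecan-1-ol
Product: 9 (2R,6S)-1-bromo-2,6-dimethyl-10-phenyldecane
Conditions: CBr4, PPh3, CH2Cl2, 0 °C → rt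
Reagents that add atoms: carbon tetrabromide, BrC(Br)(Br)Br
Why: Appel bromination at a primary carbon; the adjacent C8 centre is not involved.

**Step 5**
Reactants: 9 (2R,6S)-1-bromo-2,6-dimethyl-10-phenyldecane; 10 N-methoxy-N-methylacetamide
Product: 12 (4R,8S)-4,8-dimethyl-12-phenyldodecan-2-one, via Grignard reagent 11 (not isolated)
Conditions: Mg, THF, reflux; then 10, THF, 0 °C; 1 M HCl
Reagents that add atoms: none
Why: Weinreb ketone synthesis; the chelated tetrahedral intermediate prevents over-addition and gives the methyl ketone whose carbonyl carbon is C6.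

**Step 6**
Reactants: 12 (4R,8S)-4,8-dimethyl-12-phenyldodecan-2-one
Product: 13 (2S)-2-[(2R,6S)-2,6-dimethyl-10-phenyldecyl]-2-methyloxirane
Conditions: Me3S(O)I, NaH, THF, reflux, filter; then 12, LaLi3[(S)-binaphthoxide]3 (5 mol %), (2,4,6-(MeO)3C6H2)3P=O (5 mol %), 5 Å MS, THF, rt
Reagents that add atoms: trimethylsulfoxonium iodide, C[S+](C)(C)=O.[I-]
Why: Catalytic asymmetric Corey–Chaykovsky epoxidation of a methyl ketone, in which the lanthanum–lithium binaphthoxide complex binds the ketone and directs the ylide to the Re face of the carbonyl (reagent control over the remote C8 centre) to give the 2S epoxide.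

**Step 7**
Reactants: 13 (2S)-2-[(2R,6S)-2,6-dimethyl-10-phenyldecyl]-2-methyloxirane
Product: 14 (2R,4R,8S)-2-hydroperoxy-2,4,8-trimethyl-12-phenyldodecan-1-ol
Conditions: H2O2 (anhydrous, ca. 2 M in Et2O, 10 equiv), H3PMo12O40 (2 mol %), Et2O, rt
Reagents that add atoms: hydrogen peroxide, OO
Why: Acid-catalysed perhydrolysis of a 2,2-disubstituted epoxide, in which H2O2 should open the activated ring at the tertiary carbon with inversion, so the 2S epoxide gives the 2R hydroperoxide (C6 of the target) with C5 as CH2OH.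

**Step 8**
Reactants: 15 (E)-2-methylbut-2-enal (tiglic aldehyde); 16 (triphenylphosphoranylidene)acetaldehyde
Product: 17 (2E,4E)-4-methylhexa-2,4-dienal
Conditions: 15 (2 equiv), toluene, 80 °C
Reagents that add atoms: none
Why: Wittig reaction of a stabilised formyl ylide (E-selective); the α-branched enal is used in excess to limit a second homologation.

**Step 9**
Reactants: 14 (2R,4R,8S)-2-hydroperoxy-2,4,8-trimethyl-12-phenyldodecan-1-ol; 17 (2E,4E)-4-methylhexa-2,4-dienal
Product: 18 (3S,4E)-3-{[(2R,4R,8S)-1-hydroxy-2,4,8-trimethyl-12-phenyldodecan-2-yl]peroxy}-4-methylhex-4-enal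
Conditions: (S)-α,α-diphenylprolinol trimethylsilyl ether (20 mol %), PhCO2H (20 mol %), 17 (3 equiv), toluene, 0 °C
Reagents that add atoms: none
Why: Amine-catalysed enantioselective β-peroxidation of an enal (iminium-activated oxa-Michael addition of a tertiary hydroperoxide), in which the CPh2OSiMe3 group shields the Re face of C3 in the E,s-trans iminium so that OOH adds to the Si face and sets 3S, while the methyl groups on C4 and C5 disfavour 1,6-addition.

**Step 10**
Reactants: 18 (3S,4E)-3-{[(2R,4R,8S)-1-hydroxy-2,4,8-trimethyl-12-phenyldodecan-2-yl]peroxy}-4-methylhex-4-enal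
Product: 19 (3S,4E)-3-{[(2R,4R,8S)-1-hydroxy-2,4,8-trimethyl-12-phenyldodecan-2-yl]peroxy}-4-methylhex-4-enoic acid
Conditions: NaClO2, NaH2PO4, 2-methylbut-2-ene (20 equiv), t-BuOH/H2O, 0 °C
Reagents that add atoms: sodium chlorite, [Na+].[O-]Cl=O
Why: Pinnick oxidation of the aldehyde; chlorite should not attack the dialkyl peroxide, and the alkene scavenger intercepts HOCl before it can add to the C4 alkene.

**Step 11**
Reactants: 19 (3S,4E)-3-{[(2R,4R,8S)-1-hydroxy-2,4,8-trimethyl-12-phenyldodecan-2-yl]peroxy}-4-methylhex-4-enoic acid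
Product: 20 (3S,4E)-4-methyl-3-{[(2R,4R,8S)-2,4,8-trimethyl-1-oxo-12-phenyldodecan-2-yl]peroxy}hex-4-enoic acid
Conditions: Dess–Martin periodinane, CH2Cl2, 0 °C → rt
Reagents that add atoms: none
Why: Dess–Martin oxidation of the neopentyl primary alcohol under non-basic conditions; the aldehyde cannot enolise because C6 is quaternary.

**Step 12**
Reactants: 20 (3S,4E)-4-methyl-3-{[(2R,4R,8S)-2,4,8-trimethyl-1-oxo-12-phenyldodecan-2-yl]peroxy}hex-4-enoic acid
Product: 21 (3S,4E)-4-methyl-3-{[(3R,5R,9S)-3,5,9-trimethyl-13-phenyltridec-1-en-3-yl]peroxy}hex-4-enoic acid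
Conditions: Ph3PCH3Br (3.0 equiv), KN(SiMe3)2 (2.9 equiv), THF, 0 °C; then 20, −78 → 0 °C; aq. citric acid
Reagents that add atoms: methyltriphenylphosphonium bromide, C[P+](c1ccccc1)(c1ccccc1)c1ccccc1.[Br-]
Why: Wittig methylenation, run on the carboxylate so that C2–H is not acidic and E1cB loss of the peroxide is suppressed; hindered dialkyl peroxides should tolerate the ylide at low temperature.

**Step 13**
Reactants: 21 (3S,4E)-4-methyl-3-{[(3R,5R,9S)-3,5,9-trimethyl-13-phenyltridec-1-en-3-yl]peroxy}hex-4-enoic acid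
Product: 22 2-[(3S,6R)-6-[(2R,6S)-2,6-dimethyl-10-phenyldecyl]-4,6-dimethyl-3,6-dihydro-1,2-dioxin-3-yl]acetic acid
Conditions: second-generation Hoveyda–Grubbs catalyst RuCl2(H2IMes)(=CH-C6H4-2-O-i-Pr) (10 mol %), CH2Cl2 (2 mM), 40 °C, Ar sparge
Reagents that add atoms: none
Why: Proposed new method: ring-closing metathesis with the O–O bond itself as the tether, in which the ruthenium carbene should initiate at the monosubstituted vinyl group on C6 and the new alkylidene at C5 closes onto the trisubstituted C4 alkene by [2+2] cycloaddition and cycloreversion through a ruthenacyclobutane, expelling the C5′–C6′ end of the dienal unit. The closest known reactions are ring-closing metatheses of diallyl ethers and of N–O-tethered dienes to 3,6-dihydro-2H-pyrans and 3,6-dihydro-1,2-oxazines, together with metatheses run in the presence of remote dialkyl peroxides. The 3,6-dihydro-1,2-dioxine closes as a six-membered ring by joining two sp2 carbons (C4 and C5), helped by the fully substituted C6 (Thorpe–Ingold effect) and by the gauche C–O–O–C preference that already folds the chain. No new stereocentre is formed: C3 and C6 are carried through and C4 is left trigonal for step 14. The step needs chemoselectivity for C=C over O–O, which the electron-poor divalent ruthenium carbene and the absence of any reducing low-valent metal should secure. It also needs ring closure over oligomerisation, which high dilution and removal of the volatile alkene secure.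

**Step 14**
Reactants: 22 2-[(3S,6R)-6-[(2R,6S)-2,6-dimethyl-10-phenyldecyl]-4,6-dimethyl-3,6-dihydro-1,2-dioxin-3-yl]acetic acid
Product: 23 2-[(3S,4S,6R)-6-[(2R,6S)-2,6-dimethyl-10-phenyldecyl]-4,6-dimethyl-1,2-dioxan-3-yl]acetic acid (target)
Conditions: KO2C–N=N–CO2K (excess, in portions), AcOH, MeOH/CH2Cl2, 0 °C → rt
Reagents that add atoms: none
Why: Diimide reduction (concerted syn transfer of two hydrogens, known to spare O–O bonds of cyclic peroxides); delivery to the face of C4=C5 that carries only the C6 methyl group and the C3 hydrogen, anti to both the CH2CO2H group on C3 and the decyl chain on C6, should set 4S with the methyl group cis to both large substituents.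

**Compound list**

1 | (S)-citronellyl bromide, (6S)-8-bromo-2,6-dimethyloct-2-ene | BrCC[C@@H](C)CCC=C(C)C | starting material
2 | styrene | C=Cc1ccccc1 | starting material
3 | [(1E,5S)-7-bromo-5-methylhept-1-en-1-yl]benzene | BrCC[C@@H](C)CC/C=C/c1ccccc1 | intermediate
4 | (S)-1-bromo-3-methyl-7-phenylheptane | BrCC[C@@H](C)CCCCc1ccccc1 | intermediate
5 | (S)-3-bromo-2-methylpropan-1-ol | OC[C@H](C)CBr | starting material
6 | [(S)-3-methyl-7-phenylheptyl]magnesium bromide | Br[Mg]CC[C@@H](C)CCCCc1ccccc1 | intermediate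
7 | chloromagnesium (S)-3-bromo-2-methylpropan-1-olate | Cl[Mg]OC[C@H](C)CBr | intermediate
8 | (2R,6S)-2,6-dimethyl-10-phenyldecan-1-ol | OC[C@H](C)CCC[C@@H](C)CCCCc1ccccc1 | intermediate
9 | (2R,6S)-1-bromo-2,6-dimethyl-10-phenyldecane | BrC[C@H](C)CCC[C@@H](C)CCCCc1ccccc1 | intermediate
10 | N-methoxy-N-methylacetamide | CC(=O)N(C)OC | starting material
11 | [(2R,6S)-2,6-dimethyl-10-phenyldecyl]magnesium bromide | Br[Mg]C[C@H](C)CCC[C@@H](C)CCCCc1ccccc1 | intermediate
12 | (4R,8S)-4,8-dimethyl-12-phenyldodecan-2-one | CC(=O)C[C@H](C)CCC[C@@H](C)CCCCc1ccccc1 | intermediate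
13 | (2S)-2-[(2R,6S)-2,6-dimethyl-10-phenyldecyl]-2-methyloxirane | C[C@@]1(CO1)C[C@H](C)CCC[C@@H](C)CCCCc2ccccc2 | intermediate
14 | (2R,4R,8S)-2-hydroperoxy-2,4,8-trimethyl-12-phenyldodecan-1-ol | OC[C@](C)(OO)C[C@H](C)CCC[C@@H](C)CCCCc1ccccc1 | intermediate
15 | (E)-2-methylbut-2-enal (tiglic aldehyde) | C/C=C(\C)C=O | starting material
16 | (triphenylphosphoranylidene)acetaldehyde | O=CC=P(c1ccccc1)(c1ccccc1)c1ccccc1 | starting material
17 | (2E,4E)-4-methylhexa-2,4-dienal | C/C=C(C)/C=C/C=O | intermediate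
18 | (3S,4E)-3-{[(2R,4R,8S)-1-hydroxy-2,4,8-trimethyl-12-phenyldodecan-2-yl]peroxy}-4-methylhex-4-enal | O=CC[C@H](OO[C@@](C)(CO)C[C@H](C)CCC[C@@H](C)CCCCc1ccccc1)/C(C)=C/C | intermediate
19 | (3S,4E)-3-{[(2R,4R,8S)-1-hydroxy-2,4,8-trimethyl-12-phenyldodecan-2-yl]peroxy}-4-methylhex-4-enoic acid | OC(=O)C[C@H](OO[C@@](C)(CO)C[C@H](C)CCC[C@@H](C)CCCCc1ccccc1)/C(C)=C/C | intermediate
20 | (3S,4E)-4-methyl-3-{[(2R,4R,8S)-2,4,8-trimethyl-1-oxo-12-phenyldodecan-2-yl]peroxy}hex-4-enoic acid | OC(=O)C[C@H](OO[C@@](C)(C=O)C[C@H](C)CCC[C@@H](C)CCCCc1ccccc1)/C(C)=C/C | intermediate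
21 | (3S,4E)-4-methyl-3-{[(3R,5R,9S)-3,5,9-trimethyl-13-phenyltridec-1-en-3-yl]peroxy}hex-4-enoic acid | OC(=O)C[C@H](OO[C@@](C)(C=C)C[C@H](C)CCC[C@@H](C)CCCCc1ccccc1)/C(C)=C/C | intermediate
22 | 2-[(3S,6R)-6-[(2R,6S)-2,6-dimethyl-10-phenyldecyl]-4,6-dimethyl-3,6-dihydro-1,2-dioxin-3-yl]acetic acid | OC(=O)C[C@@H]1OO[C@](C)(C[C@H](C)CCC[C@@H](C)CCCCc2ccccc2)C=C1C | intermediate
23 | 2-[(3S,4S,6R)-6-[(2R,6S)-2,6-dimethyl-10-phenyldecyl]-4,6-dimethyl-1,2-dioxan-3-yl]acetic acid | C[C@@H](CCCCc1ccccc1)CCC[C@@H](C)C[C@]1(C)C[C@H](C)[C@H](CC(=O)O)OO1 | target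

**Step count**

Total: 14 steps. Longest linear sequence: 13 steps (steps 1–7 and 9–14; step 8 is a one-step side branch).

**Steps most likely to fail**

Step 13. The ruthenium carbene may cleave or rearrange the bis-allylic peroxide, or fail to initiate at the hindered vinyl group on the quaternary C6, so that decomposition or oligomerisation outruns ring closure. The fallback closes the ring through the C3–O bond by the established hydroperoxysilylation/oxa-Michael sequence, with C4 taken from the chiral pool. It sets out from ketone 12 and comes back at target 23.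
- Ketone 12 is converted (LiN(i-Pr)2, THF, −78 °C; PhNTf2) into the less substituted enol triflate (4R,8S)-4,8-dimethyl-12-phenyldodec-1-en-2-yl trifluoromethanesulfonate F1.
- Negishi coupling with the zinc reagent from methyl (R)-3-bromo-2-methylpropanoate (Zn, LiCl; Pd(PPh3)4, THF) gives methyl (2S,6R,10S)-2,6,10-trimethyl-4-methylidene-14-phenyltetradecanoate F2.
- i-Bu2AlH (CH2Cl2, −78 °C) gives (2S,6R,10S)-2,6,10-trimethyl-4-methylidene-14-phenyltetradecanal F3, and Ph3P=CHCO2Me gives methyl (2E,4S,8R,12S)-4,8,12-trimethyl-6-methylidene-16-phenylhexadec-2-enoate F4.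
- Mukaiyama–Isayama peroxidation (Co(thd)2, O2, Et3SiH) gives methyl (2E,4S,8R,12S)-4,6,8,12-tetramethyl-16-phenyl-6-[(triethylsilyl)peroxy]hexadec-2-enoate F5 as both C6 epimers.
- Bu4NF frees methyl (2E,4S,8R,12S)-6-hydroperoxy-4,6,8,12-tetramethyl-16-phenylhexadec-2-enoate F6, which closes (Et2NH, CF3CH2OH) by 6-exo oxa-Michael addition to methyl 2-[(3S,4S,6R)-6-[(2R,6S)-2,6-dimethyl-10-phenyldecyl]-4,6-dimethyl-1,2-dioxan-3-yl]acetate F7.
- The ring isomers are separated at F7 and LiOH (THF/H2O) gives 23. This path gives up control at C6.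

Step 9. The β-peroxy enamine may collapse to the epoxy aldehyde with loss of the tertiary alkoxide, or the free C5 hydroxyl may divert the iminium ion into a cyclic peroxyacetal. The fallback makes the C3–O bond first and the C2–C3 bond second. It sets out from 14 and 15 and comes back at acid 19.
- 14 and tiglic aldehyde 15 are condensed (TsOH cat., MgSO4, CH2Cl2) to (6R)-3-[(2E)-but-2-en-2-yl]-6-[(2R,6S)-2,6-dimethyl-10-phenyldecyl]-6-methyl-1,2,4-trioxane F8, whose acetal carbon is the future C3.
- TiCl4 and 1-(tert-butyldimethylsilyloxy)-1-methoxyethene (CH2Cl2, −78 °C) ionise the C–O(alkyl) bond to a peroxycarbenium ion, which is trapped at C3 to give methyl (3S,4E)-3-{[(2R,4R,8S)-1-hydroxy-2,4,8-trimethyl-12-phenyldodecan-2-yl]peroxy}-4-methylhex-4-enoate F9 with the C5 hydroxyl set free.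
- This Mukaiyama-type substitution has no control at C3, so the 3S isomer is separated by chromatography; LiOH then gives 19.

Step 14. Diimide may react too slowly with the hindered trisubstituted alkene next to the quaternary C6, or deliver hydrogen to both ring faces. The fallback replaces the concerted transfer by a stepwise hydrogen-atom-transfer hydrogenation (Mn(dpm)3 cat., PhSiH3, t-BuOOH, i-PrOH, rt, O2 excluded). This reduces hindered trisubstituted alkenes through the tertiary C4 radical, which sits in the ring where the geometry for attack on the O–O bond is poor and should be quenched from the less hindered face. It sets out from 22 and comes back at 23 without new isolated compounds.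

**Further compounds**

F1 | step 13 | (4R,8S)-4,8-dimethyl-12-phenyldodec-1-en-2-yl trifluoromethanesulfonate | C=C(OS(=O)(=O)C(F)(F)F)C[C@H](C)CCC[C@@H](C)CCCCc1ccccc1
F2 | step 13 | methyl (2S,6R,10S)-2,6,10-trimethyl-4-methylidene-14-phenyltetradecanoate | COC(=O)[C@@H](C)CC(=C)C[C@H](C)CCC[C@@H](C)CCCCc1ccccc1
F3 | step 13 | (2S,6R,10S)-2,6,10-trimethyl-4-methylidene-14-phenyltetradecanal | O=C[C@@H](C)CC(=C)C[C@H](C)CCC[C@@H](C)CCCCc1ccccc1
F4 | step 13 | methyl (2E,4S,8R,12S)-4,8,12-trimethyl-6-methylidene-16-phenylhexadec-2-enoate | COC(=O)/C=C/[C@@H](C)CC(=C)C[C@H](C)CCC[C@@H](C)CCCCc1ccccc1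
F5 | step 13 | methyl (2E,4S,8R,12S)-4,6,8,12-tetramethyl-16-phenyl-6-[(triethylsilyl)peroxy]hexadec-2-enoate (both C6 epimers) | COC(=O)/C=C/[C@@H](C)CC(C)(OO[Si](CC)(CC)CC)C[C@H](C)CCC[C@@H](C)CCCCc1ccccc1
F6 | step 13 | methyl (2E,4S,8R,12S)-6-hydroperoxy-4,6,8,12-tetramethyl-16-phenylhexadec-2-enoate (both C6 epimers) | COC(=O)/C=C/[C@@H](C)CC(C)(OO)C[C@H](C)CCC[C@@H](C)CCCCc1ccccc1
F7 | step 13 | methyl 2-[(3S,4S,6R)-6-[(2R,6S)-2,6-dimethyl-10-phenyldecyl]-4,6-dimethyl-1,2-dioxan-3-yl]acetate | COC(=O)C[C@@H]1OO[C@](C)(C[C@H](C)CCC[C@@H](C)CCCCc2ccccc2)C[C@@H]1C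
F8 | step 9 | (6R)-3-[(2E)-but-2-en-2-yl]-6-[(2R,6S)-2,6-dimethyl-10-phenyldecyl]-6-methyl-1,2,4-trioxane (both C3 epimers) | C/C=C(\C)C1OC[C@@](C)(C[C@H](C)CCC[C@@H](C)CCCCc2ccccc2)OO1
F9 | step 9 | methyl (3S,4E)-3-{[(2R,4R,8S)-1-hydroxy-2,4,8-trimethyl-12-phenyldodecan-2-yl]peroxy}-4-methylhex-4-enoate | COC(=O)C[C@H](OO[C@@](C)(CO)C[C@H](C)CCC[C@@H](C)CCCCc1ccccc1)/C(C)=C/C
F0 | step 14 | none | none
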